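**Plan**
- Retrosynthesis: the C9–Br and C10–Cl bonds are cut back to a C9=C10 olefin and C4–Br to a C4–O bond (inversion). The C1–C6 bond of ring A is cut next, then C3–C4 (Grignard addition) and the two C5–CH3 bonds.
- Enabling feature: spiro atom C6 carries C1, the ring A carbon that bears the exo-methylene. A C1 alkenyl triflate can therefore add across the C6=C11 double bond of a ring B cyclohexa-1,4-diene, whose alkyl-bearing carbons C6 and C9 are the para carbons of a p-tolyl ring.
- Forward order: ring B is carried as the arene and unmasked by Birch reduction; ring A closes in step 10 (6-exo Heck); ring B is then adjusted to the C9=C10 olefin and halogenated.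
- Stereochemistry: C4 comes from a Corey–Bakshi–Shibata reduction. C6 is set in the Heck step by the C4 silyl ether (chair transition state), reinforced by the chiral bisphosphine. C4–Br arises by inversion. C10 and C9 come from anti chlorohydroxylation on the ring B face opposite the axial C1, then bromide for hydroxyl with retention.

Key step: step 10

Numbering remark: the spiro[5.5]undecane numbering of the target is used for every intermediate (ring A = C1–C6, ring B = C6–C11; C1 exo-methylene carbon, C4 CHBr, C5 CMe2, C6 spiro atom, C9 CBrMe, C10 CHCl).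
Assumption: (R)-BINAP is taken as the ligand antipode whose preferred olefin face is the one already favoured by the (4S)-silyl ether; if the pairing is mismatched, (S)-BINAP replaces it with no other change.

**Route**

Step 1
Reactants: 1 4-methylphenylacetonitrile; 2 iodomethane
Product: 3 2-methyl-2-(4-methylphenyl)propanenitrile
Conditions: NaH (2.4 equiv), MeI (2.6 equiv), THF, 0 °C to rt
Reagents that add atoms: iodomethane (compound 2), CI
Why: Twofold α-alkylation of the benzylic nitrile anion stops at the quaternary stage and installs both C5 methyl groups.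

Step 2
Reactants: 3 2-methyl-2-(4-methylphenyl)propanenitrile
Product: 5 2-methyl-2-(4-methylphenyl)propanal, via aluminium aldimine 4 (not isolated)
Conditions: i-Bu2AlH (1.2 equiv), toluene, −78 to 0 °C; then 1 M HCl, 0 °C
Reagents that add atoms: water, O
Why: Partial hydride reduction of a nitrile with i-Bu2AlH halts at the N-aluminated aldimine, which hydrolyses on acidic work-up to the non-enolisable aldehyde whose carbonyl carbon is C4.

Step 3
Reactants: 5 2-methyl-2-(4-methylphenyl)propanal; 6 2-(2-bromoethyl)-2-methyl-1,3-dioxolane
Product: 8 rac-4-methyl-1-(2-methyl-1,3-dioxolan-2-yl)-4-(4-methylphenyl)pentan-3-ol, via Grignard reagent 7 (not isolated)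
Conditions: Mg, THF, 20–25 °C; then 5, 0 °C to rt; aq NH4Cl
Reagents that add atoms: none
Why: Grignard addition of the ketal-protected 3-oxobutyl reagent, kept below 30 °C because it decomposes on heating, forms the C3–C4 bond and brings in C1 to C3 and the future exo-methylene carbon, the carbinol being racemic until steps 4 and 5.

Step 4
Reactants: 8 rac-4-methyl-1-(2-methyl-1,3-dioxolan-2-yl)-4-(4-methylphenyl)pentan-3-ol
Product: 9 4-methyl-1-(2-methyl-1,3-dioxolan-2-yl)-4-(4-methylphenyl)pentan-3-one
Conditions: Dess–Martin periodinane (1.3 equiv), NaHCO3, CH2Cl2, 0 °C to rt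
Reagents that add atoms: none
Why: Dess–Martin oxidation of the hindered secondary alcohol under bicarbonate buffering gives the tert-alkyl ketone without opening the dioxolane.

Step 5
Reactants: 9 4-methyl-1-(2-methyl-1,3-dioxolan-2-yl)-4-(4-methylphenyl)pentan-3-one
Product: 10 (3S)-4-methyl-1-(2-methyl-1,3-dioxolan-2-yl)-4-(4-methylphenyl)pentan-3-ol
Conditions: (R)-2-methyl-CBS-oxazaborolidine [(3aR)-1-methyl-3,3-diphenyltetrahydro-1H,3H-pyrrolo[1,2-c][1,3,2]oxazaborole] (0.2 equiv), BH3·SMe2 (1.0 equiv), THF, −20 to 0 °C; then MeOH, aq NH4Cl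
Reagents that add atoms: none
Why: In this Corey–Bakshi–Shibata reduction the tertiary CMe2Ar group acts as the large and the CH2 chain as the small substituent, so the (R)-oxazaborolidine should deliver hydride to the face that gives the (S)-carbinol at C4.

Step 6
Reactants: 10 (3S)-4-methyl-1-(2-methyl-1,3-dioxolan-2-yl)-4-(4-methylphenyl)pentan-3-ol
Product: 11 tert-butyldimethyl{[(3S)-4-methyl-1-(2-methyl-1,3-dioxolan-2-yl)-4-(4-methylphenyl)pentan-3-yl]oxy}silane
Conditions: TBSOTf (1.5 equiv), 2,6-lutidine (3 equiv), CH2Cl2, −78 to 0 °C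
Reagents that add atoms: tert-butyldimethylsilyl trifluoromethanesulfonate, CC(C)(C)[Si](C)(C)OS(=O)(=O)C(F)(F)F
Why: Silylation with a silyl triflate and a hindered pyridine base is the standard protection of a neopentylic secondary alcohol, and the ether prevents lactol formation in step 8, survives the bases of steps 9 and 10 and later serves as the bulky equatorial group that steers step 10.

Step 7
Reactants: 11 tert-butyldimethyl{[(3S)-4-methyl-1-(2-methyl-1,3-dioxolan-2-yl)-4-(4-methylphenyl)pentan-3-yl]oxy}silane
Product: 12 tert-butyldimethyl{[(3S)-4-methyl-4-(4-methylcyclohexa-1,4-dien-1-yl)-1-(2-methyl-1,3-dioxolan-2-yl)pentan-3-yl]oxy}silane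
Conditions: Li (10 equiv), NH3(l)/THF/t-BuOH, −78 to −33 °C; solid NH4Cl
Reagents that add atoms: none
Why: Birch reduction of a para-dialkylbenzene leaves both alkyl-bearing carbons (C6 and C9) on the double bonds of the 1,4-diene, and the silyl ether and the dioxolane are inert to the dissolving metal.

Step 8
Reactants: 12 tert-butyldimethyl{[(3S)-4-methyl-4-(4-methylcyclohexa-1,4-dien-1-yl)-1-(2-methyl-1,3-dioxolan-2-yl)pentan-3-yl]oxy}silane
Product: 13 (5S)-5-[(tert-butyldimethylsilyl)oxy]-6-methyl-6-(4-methylcyclohexa-1,4-dien-1-yl)heptan-2-one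
Conditions: pyridinium p-toluenesulfonate (0.3 equiv), acetone/H2O (10:1), 40 °C, argon
Reagents that add atoms: water, O
Why: Mild acid-catalysed ketal hydrolysis frees the methyl ketone while the hindered silyl ether and the unconjugated diene should be left untouched.

Step 9
Reactants: 13 (5S)-5-[(tert-butyldimethylsilyl)oxy]-6-methyl-6-(4-methylcyclohexa-1,4-dien-1-yl)heptan-2-one
Product: 15 (5S)-5-[(tert-butyldimethylsilyl)oxy]-6-methyl-6-(4-methylcyclohexa-1,4-dien-1-yl)hept-1-en-2-yl trifluoromethanesulfonate, via potassium enolate 14 (not isolated)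
Conditions: KN(SiMe3)2 (1.2 equiv), THF, −78 °C; then PhNTf2 (1.3 equiv), −78 to 0 °C
Reagents that add atoms: N-phenylbis(trifluoromethanesulfonimide), O=S(=O)(N(c1ccccc1)S(=O)(=O)C(F)(F)F)C(F)(F)F
Why: Kinetic deprotonation of the methyl ketone at its methyl group by a hindered amide base followed by O-sulfonylation (enol triflate formation) gives the terminal 2-triflyloxy-1-alkene, whose carbon C1 already carries the future exo-methylene.

Step 10
Reactants: 15 (5S)-5-[(tert-butyldimethylsilyl)oxy]-6-methyl-6-(4-methylcyclohexa-1,4-dien-1-yl)hept-1-en-2-yl trifluoromethanesulfonate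
Product: 16 (4S,6S)-4-[(tert-butyldimethylsilyl)oxy]-5,5,9-trimethyl-1-methylidenespiro[5.5]undeca-8,10-diene
Conditions: Pd(OAc)2 (0.10 equiv), (R)-BINAP (0.15 equiv), 1,2,2,6,6-pentamethylpiperidine (3 equiv), toluene, 80 °C
Reagents that add atoms: none
Why: Zerovalent palladium, formed in situ from Pd(OAc)2 and (R)-BINAP, inserts into the C1–OTf bond to give a cationic vinylpalladium species (divalent palladium) that binds the trisubstituted C6=C11 olefin of ring B; syn migratory insertion joins C1 to C6 and places palladium on C11, and because C6 is now quaternary the syn β-hydride can only come from C10, which releases the C10=C11 olefin in conjugation with C8=C9 while the amine base returns the catalyst to zerovalent palladium. The closest known reaction type is the asymmetric intramolecular Heck cyclisation of alkenyl triflates onto cyclohexadienes and trisubstituted olefins that creates quaternary and spiro carbon centres. Ring A closes in the 6-exo-trig mode, the 7-endo alternative (bond to C11) being disfavoured by the four-atom tether, the geminal dimethyl group at C5 and the need to place palladium on a tertiary neopentyl carbon. The new stereocentre C6 is controlled by the C4 stereocentre through a chair-like transition state in which the silyloxy group is equatorial and the reacting olefin carbon C11 must stand axial to keep Pd–C1 and C6=C11 coplanar, so that C11 ends trans to the C4 oxygen as required for (6S), and the chiral pocket of (R)-BINAP is meant to reinforce this face. The step needs site selectivity for C6=C11 over C8=C9, which the tether secures because only C6=C11 can reach the vinylpalladium, and it needs cyclisation to outrun palladium hydride-mediated isomerisation or dehydrogenation of the 1,4-diene, for which the triflate (cationic pathway) and the hindered amine base are chosen.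

Step 11
Reactants: 16 (4S,6S)-4-[(tert-butyldimethylsilyl)oxy]-5,5,9-trimethyl-1-methylidenespiro[5.5]undeca-8,10-diene
Product: 17 (4S,6S)-4-[(tert-butyldimethylsilyl)oxy]-5,5,9-trimethyl-1-methylidenespiro[5.5]undec-9-ene
Conditions: (η6-naphthalene)Cr(CO)3 (0.2 equiv), H2 (50 atm), THF, 40 °C
Reagents that add atoms: none
Why: Chromium tricarbonyl-catalysed 1,4-hydrogenation adds hydrogen to the termini C8 and C11 of the s-cis ring B diene and leaves the C9=C10 olefin, whereas the isolated exo-methylene cannot bind as a diene and should not be reduced.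

Step 12
Reactants: 17 (4S,6S)-4-[(tert-butyldimethylsilyl)oxy]-5,5,9-trimethyl-1-methylidenespiro[5.5]undec-9-ene
Product: 18 (4S,6S)-5,5,9-trimethyl-1-methylidenespiro[5.5]undec-9-en-4-ol
Conditions: Bu4NF (3 equiv), THF, 50 °C
Reagents that add atoms: none
Why: Fluoride-mediated desilylation frees the C4 hydroxyl under non-acidic conditions that preserve the exo-methylene and the trisubstituted olefin.

Step 13
Reactants: 18 (4S,6S)-5,5,9-trimethyl-1-methylidenespiro[5.5]undec-9-en-4-ol
Product: 20 (4R,6S)-4-bromo-5,5,9-trimethyl-1-methylidenespiro[5.5]undec-9-ene, via alkoxyphosphonium bromide 19 (not isolated)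
Conditions: PPh3 (3 equiv), CBr4 (3 equiv), toluene, 70 °C
Reagents that add atoms: tetrabromomethane, BrC(Br)(Br)Br
Why: In this Appel reaction bromide displaces the oxyphosphonium group from the rear, so the (4S)-alcohol should give the (4R)-bromide under neutral conditions that spare both olefins, a displacement of a type precedented for neopentylic 2,2-dimethylcyclohexanols although elimination competes.

Step 14
Reactants: 20 (4R,6S)-4-bromo-5,5,9-trimethyl-1-methylidenespiro[5.5]undec-9-ene
Product: 21 (4R,6S,9S,10S)-4-bromo-10-chloro-5,5,9-trimethyl-1-methylidenespiro[5.5]undecan-9-ol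
Conditions: trichloroisocyanuric acid (0.36 equiv), acetone/H2O (4:1), 0 °C
Reagents that add atoms: trichloroisocyanuric acid, O=C1N(Cl)C(=O)N(Cl)C(=O)N1Cl; water, O
Why: In this electrophilic chlorohydroxylation the electron-rich trisubstituted C9=C10 olefin should react in preference to the exo-methylene flanked by the spiro carbon, chlorine is expected to enter C10 from the ring B face opposite the axial C1 (the face of C5) and water to open the chloronium-like ion at tertiary C9 from the other side, which sets (10S) and (9S) by anti addition.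

Step 15
Reactants: 21 (4R,6S,9S,10S)-4-bromo-10-chloro-5,5,9-trimethyl-1-methylidenespiro[5.5]undecan-9-ol
Product: 23 obtusane [(4R,6S,9S,10S)-4,9-dibromo-10-chloro-5,5,9-trimethyl-1-methylidenespiro[5.5]undecane], via imidate bromide 22 (not isolated)
Conditions: 1-bromo-N,N,2-trimethylprop-1-en-1-amine (1.5 equiv), CH2Cl2, −20 °C to rt
Reagents that add atoms: 1-bromo-N,N,2-trimethylprop-1-en-1-amine, CC(C)=C(Br)N(C)C
Why: Deoxybromination of a tertiary alcohol with an α-bromoenamine runs under neutral, HBr-free conditions that the exo-methylene should tolerate; the tertiary iminium ether ionises at C9 and the bromide of the contact ion pair is expected to return to the face the amide leaves, anti to the C10 chlorine that shields or bridges the other face, so that C9 should keep its (S) configuration (net retention).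

**Compound list**

1 | 4-methylphenylacetonitrile | Cc1ccc(CC#N)cc1 | starting material
2 | iodomethane | CI | starting material
3 | 2-methyl-2-(4-methylphenyl)propanenitrile | Cc1ccc(cc1)C(C)(C)C#N | intermediate
4 | N-(diisobutylalumanyl)-2-methyl-2-(4-methylphenyl)propan-1-imine (aluminium aldimine) | Cc1ccc(cc1)C(C)(C)C=N[Al](CC(C)C)CC(C)C | intermediate (not isolated)
5 | 2-methyl-2-(4-methylphenyl)propanal | Cc1ccc(cc1)C(C)(C)C=O | intermediate
6 | 2-(2-bromoethyl)-2-methyl-1,3-dioxolane | CC1(CCBr)OCCO1 | starting material
7 | [2-(2-methyl-1,3-dioxolan-2-yl)ethyl]magnesium bromide (Grignard reagent) | CC1(CC[Mg]Br)OCCO1 | intermediate (not isolated)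
8 | rac-4-methyl-1-(2-methyl-1,3-dioxolan-2-yl)-4-(4-methylphenyl)pentan-3-ol | CC1(CCC(O)C(C)(C)c2ccc(C)cc2)OCCO1 | intermediate
9 | 4-methyl-1-(2-methyl-1,3-dioxolan-2-yl)-4-(4-methylphenyl)pentan-3-one | CC1(CCC(=O)C(C)(C)c2ccc(C)cc2)OCCO1 | intermediate
10 | (3S)-4-methyl-1-(2-methyl-1,3-dioxolan-2-yl)-4-(4-methylphenyl)pentan-3-ol | CC1(CC[C@H](O)C(C)(C)c2ccc(C)cc2)OCCO1 | intermediate
11 | tert-butyldimethyl{[(3S)-4-methyl-1-(2-methyl-1,3-dioxolan-2-yl)-4-(4-methylphenyl)pentan-3-yl]oxy}silane | CC1(CC[C@H](O[Si](C)(C)C(C)(C)C)C(C)(C)c2ccc(C)cc2)OCCO1 | intermediate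
12 | tert-butyldimethyl{[(3S)-4-methyl-4-(4-methylcyclohexa-1,4-dien-1-yl)-1-(2-methyl-1,3-dioxolan-2-yl)pentan-3-yl]oxy}silane | CC1(CC[C@H](O[Si](C)(C)C(C)(C)C)C(C)(C)C2=CCC(C)=CC2)OCCO1 | intermediate
13 | (5S)-5-[(tert-butyldimethylsilyl)oxy]-6-methyl-6-(4-methylcyclohexa-1,4-dien-1-yl)heptan-2-one | CC(=O)CC[C@H](O[Si](C)(C)C(C)(C)C)C(C)(C)C1=CCC(C)=CC1 | intermediate
14 | potassium (5S)-5-[(tert-butyldimethylsilyl)oxy]-6-methyl-6-(4-methylcyclohexa-1,4-dien-1-yl)hept-1-en-2-olate | [K+].C=C([O-])CC[C@H](O[Si](C)(C)C(C)(C)C)C(C)(C)C1=CCC(C)=CC1 | intermediate (not isolated)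
15 | (5S)-5-[(tert-butyldimethylsilyl)oxy]-6-methyl-6-(4-methylcyclohexa-1,4-dien-1-yl)hept-1-en-2-yl trifluoromethanesulfonate | C=C(OS(=O)(=O)C(F)(F)F)CC[C@H](O[Si](C)(C)C(C)(C)C)C(C)(C)C1=CCC(C)=CC1 | intermediate (precursor of the key step)
16 | (4S,6S)-4-[(tert-butyldimethylsilyl)oxy]-5,5,9-trimethyl-1-methylidenespiro[5.5]undeca-8,10-diene | C=C1CC[C@H](O[Si](C)(C)C(C)(C)C)C(C)(C)[C@]12CC=C(C)C=C2 | intermediate (product of the key step)
17 | (4S,6S)-4-[(tert-butyldimethylsilyl)oxy]-5,5,9-trimethyl-1-methylidenespiro[5.5]undec-9-ene | C=C1CC[C@H](O[Si](C)(C)C(C)(C)C)C(C)(C)[C@]12CCC(C)=CC2 | intermediate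
18 | (4S,6S)-5,5,9-trimethyl-1-methylidenespiro[5.5]undec-9-en-4-ol | C=C1CC[C@H](O)C(C)(C)[C@]12CCC(C)=CC2 | intermediate
19 | {[(4S,6S)-5,5,9-trimethyl-1-methylidenespiro[5.5]undec-9-en-4-yl]oxy}triphenylphosphonium bromide | C=C1CC[C@H](O[P+](c3ccccc3)(c3ccccc3)c3ccccc3)C(C)(C)[C@]12CCC(C)=CC2.[Br-] | intermediate (not isolated)
20 | (4R,6S)-4-bromo-5,5,9-trimethyl-1-methylidenespiro[5.5]undec-9-ene | C=C1CC[C@@H](Br)C(C)(C)[C@]12CCC(C)=CC2 | intermediate
21 | (4R,6S,9S,10S)-4-bromo-10-chloro-5,5,9-trimethyl-1-methylidenespiro[5.5]undecan-9-ol | C=C1CC[C@@H](Br)C(C)(C)[C@]12CC[C@](C)(O)[C@@H](Cl)C2 | intermediate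
22 | N-[1-{[(4R,6S,9S,10S)-4-bromo-10-chloro-5,5,9-trimethyl-1-methylidenespiro[5.5]undecan-9-yl]oxy}-2-methylpropylidene]-N-methylmethanaminium bromide (imidate bromide) | C=C1CC[C@@H](Br)C(C)(C)[C@]12CC[C@](C)(OC(C(C)C)=[N+](C)C)[C@@H](Cl)C2.[Br-] | intermediate (not isolated)
23 | obtusane, (4R,6S,9S,10S)-4,9-dibromo-10-chloro-5,5,9-trimethyl-1-methylidenespiro[5.5]undecane | C=C1CC[C@@H](Br)C(C)(C)[C@]12CC[C@](C)(Br)[C@@H](Cl)C2 | target

**Step count and risks**

Total step count: 15. Longest linear sequence: 15 steps (1 to 23); bromide 6 enters in step 3.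

Steps most likely to fail:

Step 15 (tertiary bromide at C9). Ionisation may give a free, non-bridged β-chloro cation; bromide would then be delivered axially on the C5 face (epimerisation at C9), or a proton would be lost to give olefins. The fallback sets out from olefin 20 and returns at target 23, and makes both carbon–halogen bonds by bromonium opening instead. BrCl (CH2Cl2, −78 °C) is added to 20; bromonium formation is reversible, so the product is fixed at the opening step, where chloride can attack tertiary C9 in the chair-like trans-diaxial mode only for the bromonium on the C1 face. This should give (4R,6S,9R,10R)-4,10-dibromo-9-chloro-5,5,9-trimethyl-1-methylidenespiro[5.5]undecane F1. Trans-diaxial vicinal bromochlorides are known to interchange their halogens thermally, each halogen moving to the neighbouring carbon on its own face. Warming F1 in MeCN at 60 °C should therefore move bromine to C9 and chlorine to C10 and give the trans-diequatorial isomer, which is 23.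

Step 13 (bromide for hydroxyl at C4). The rear of C4 is flanked by an axial C5 methyl group and by a ring B methylene on C6, so loss of the oxyphosphonium group by elimination toward C3 or a 1,2-shift from C5 may outrun substitution. The fallback sets out from alcohol 18 and returns at bromide 20, and separates activation from displacement. Tf2O and pyridine (CH2Cl2, −40 °C) should give (4S,6S)-5,5,9-trimethyl-1-methylidenespiro[5.5]undec-9-en-4-yl trifluoromethanesulfonate F2. This sulfonate is then treated cold with Bu4NBr in toluene (−20 °C to rt), so that a far better leaving group meets a non-basic, poorly solvated bromide at a temperature where elimination is slow; inversion again gives the (4R)-bromide.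

Step 10 (Heck spirocyclisation). Insertion at C6, next to the quaternary C5, may be slow. That would leave time for loss of the triflate and for palladium hydride-mediated double-bond migration or dehydrogenation of the 1,4-diene to the arene under hot, basic conditions; the ligand may also oppose the facial bias of the substrate. The fallback sets out from triflate 15 and returns at 16, and reaches the same C1 vinylpalladium by hydropalladation instead of oxidative addition. LiN(i-Pr)2 (2.2 equiv, THF, −78 °C) eliminates the triflate to the terminal alkyne tert-butyldimethyl{[(3S)-2-methyl-2-(4-methylcyclohexa-1,4-dien-1-yl)hept-6-yn-3-yl]oxy}silane F3. Pd2(dba)3·CHCl3, AcOH and PPh3 (benzene, 40 °C) then effect an enyne cycloisomerisation of the Alder-ene type. The palladium hydride adds across the alkyne with palladium on C1; insertion into C6=C11 and β-hydride loss toward C10 follow as in step 10, without triflate, amine base or high temperature. The configuration at C6 is then left to the C4 silyl ether alone.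

Further compounds
F1 | step 15 | (4R,6S,9R,10R)-4,10-dibromo-9-chloro-5,5,9-trimethyl-1-methylidenespiro[5.5]undecane | C=C1CC[C@@H](Br)C(C)(C)[C@]12CC[C@@](C)(Cl)[C@H](Br)C2
F2 | step 13 | (4S,6S)-5,5,9-trimethyl-1-methylidenespiro[5.5]undec-9-en-4-yl trifluoromethanesulfonate | C=C1CC[C@H](OS(=O)(=O)C(F)(F)F)C(C)(C)[C@]12CCC(C)=CC2
F3 | step 10 | tert-butyldimethyl{[(3S)-2-methyl-2-(4-methylcyclohexa-1,4-dien-1-yl)hept-6-yn-3-yl]oxy}silane | C#CCC[C@H](O[Si](C)(C)C(C)(C)C)C(C)(C)C1=CCC(C)=CC1
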